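The constants were drawn at random within sensible limits; the rest is arithmetic.

The reading falls at 80 s in both flasks. This meeting had to say beforehand what the peaks would show then.

- zeta: free monomer 2.0 mM; transfer agent 0.0600 mM; initiator 2 mol%; temperature 20 °C; time 80 s
- theta: free monomer 2.0 mM; transfer agent 0.0600 mM; initiator 2 mol%; temperature 45 °C; time 80 s

    living end + transfer agent → dead chain (k1 = 310 /M/s, Ea1 = 37.0 kJ/mol)
    free monomer + initiator → living end + monomer in chains (k2 = 1000 /M/s, Ea2 = 43.0 kJ/mol)
    monomer in chains ⇌ isomer of the product (K3 = 0.55, k3 = 0.0088 /s, Ea3 = 83.0 kJ/mol, ΔH3 = −47.0 kJ/mol)
    free monomer → uncatalysed product (k4 = 0.030 /s, Ea4 = 70.0 kJ/mol)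
    free monomer + living end → monomer in chains + living end, rate k5*[living end]*[free monomer] (k5 = 800 /M/s, Ea5 = 40.0 kJ/mol)
    (constants at 20 °C)

- the list of constants is for 20 °C, to be carried to other temperatures by the activation energies and enthalpies

- the flask that comes out highest in share of monomer in chains in all that became monomer in chains or isomer of the product or uncatalysed product, or "all alike" when all lie within 1.5 percentage points (zeta / theta / all alike)
- share of monomer in chains in all that became monomer in chains or isomer of the product or uncatalysed product, zeta
- share of monomer in chains in all that became monomer in chains or isomer of the product or uncatalysed product, theta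

Item one. I proposed to look for the one concentration that sets the order of the rate. Free monomer leaves by propagation and by the uncatalysed step. Both are first order in [free monomer], so [free monomer] cancels from their ratio and [living end] stays. Propagation is thus pseudo-first-order, with [living end] inside its constant.

I argued that the pool fills early in zeta. An initiator lasts about 0.500 s there, shorter than the free monomer's 16.1 s. So I set [living end] at the initiator charge, 0.0400 mM.

Zeta's propagation then runs at 0.0320 /s against the uncatalysed 0.030 /s, which gives 51.6%. I called this the chain fraction: the propagation constant times [living end], divided by that product plus the uncatalysed constant.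

In theta, propagation gains a factor 3.6 and the uncatalysed step a factor 9.6. So 0.116 /s meets 0.287 /s, and the chain fraction drops to 28.9%.

Chains also pass to the isomer. In theta the equilibrium constant falls to 0.121, and the relaxation half-life of 0.585 s is shorter than the run. Dividing by one plus the constant, I committed to 25.7% for theta. The same division in zeta gave 33.3%, but I held that figure as rough. It counts a full relaxation, and zeta's relaxation half-life of 27.9 s is about a third of the run. Chains made late in zeta have had less time than that to relax. I still named zeta highest.

I warned that the pool sags. Transfer agent gives living ends a life of 53.8 s in zeta, against 16.1 s for the free monomer. In theta the figures are 16.3 s and 2.48 s.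

Item two. The forecast named zeta, with 32.2% for zeta and 23.5% for theta. Its ground was that “warming favours the uncatalysed route because it has the higher activation energy”. My two figures stood above its two.

Item three. The flasks give zeta highest, 32.8% against 23.7% for theta. The forecast stands on all three counts.

In theta, chains and isomer together read 26.6% at 80.0 s, against a chain fraction of 28.9%. The neighbour is theta charged with 8.0 mM of free monomer, initiator still at 2 mol%. Its pool starts at 0.160 mM, so propagation runs at 0.465 /s against the same 0.287 /s. The chain fraction of the neighbour is then 61.9%, and the division by one plus 0.121 leaves 55.2% in chains. The neighbour flask reads 53.9% at 80.0 s.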